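## The problem

Target 19 is an aryltetralin of the isolariciresinol type. A guaiacol ring A (C7 phenol, C6 methoxy) is fused through C4a and C8a to a saturated six-membered ring B. Ring B carries a 4-hydroxy-3-methoxyphenyl group at C1, an acetoxymethyl group at C2 and a hydroxymethyl group at C3; C4 is the benzylic CH2.

The three contiguous stereocentres are (1S,2R,3R), with all three substituents mutually trans. Ring B is the only ring to be made, but it must be made in one absolute sense.

C2 and C3 form a trans pair that an E-alkene can deliver. C1 is doubly benzylic and can be set last, relative to C2, but only if hydrogen enters cis to the C2 arm. An external hydride attacking a C1 cation would do the opposite: allylic 1,3-strain with the C1 aryl group turns the C2 arm axial, the hydride enters anti to it, and the 1,2-cis epimer results. The configuration at C1 must therefore be relayed from C2.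

The two one-carbon arms differ only by an acetyl group. A 1,4-diol monoacetate can lose or shift its acetyl group under base or acid, so the arms must be different from the moment they are introduced and the last steps must be neutral.

The two free phenols are electron-rich and oxidisable, the one para to C1 towards a quinone methide. They stay masked to the end by groups that leave without touching the acetate.

The feature that opens the route is that C1–C2–C3–C4 bridges the two ortho positions of ring A. Ring B is thus the formal adduct of an o-quinodimethane (C4, C4a, C8a, C1) with a trans-disubstituted alkene (C2, C3). Because C1 bears an aryl group and can temporarily bear a hydroxyl, that diene is the photoenol of a 2-methylbenzophenone.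

## Retrosynthesis

**19 ⇒ 18 (three O–benzyl bonds).** The two phenols and the C3 carbinol are masked as benzyl ethers in 18. One neutral hydrogenolysis frees all three; the acetate and the C1–H bond are not affected. Mixed protecting groups would add steps and acidic or basic deprotections next to a migration-prone acetate. The forward step only has to stay neutral.

**18 ⇒ 17 ⇒ 14 ⇒ 13 (acetyl C–O and C1–H).** The acetate is put on the C2 carbinol 17. The C1–H bond of 17 is traced to a tertiary C1 hydroxyl, removed through the diarylcarbenium ion 15. Since an external silane would enter anti to the C2 arm, the hydride is tied to the C2 oxygen as the diisopropylsilyl ether 14. From there it can reach C1 only on the face of that arm. The oxygen that carries the tether is the one that is acetylated afterwards, so acetylation follows the reduction. Diol 13 is the precursor. The forward reaction must ionise C1 without cleaving the Si–O tether and must be run dilute.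

**13 ⇒ 12 (C2 carbinol from an acyl group).** The C2 carbinol comes from reductive cleavage of the N-acyl oxazolidinone 12. This is what keeps the arms apart: the C2 arm arrives as a carbonyl, the C3 arm as a benzyl ether. The reduction must not open the β-hydroxy imide by retro-aldol cleavage.

**12 ⇒ 7 + 10 (C1–C2 and C3–C4; key step).** Both ring B bonds that flank the trans pair are cut at once, giving benzophenone 7 and enoyl imide 10.
- Against a cut at C1–C8a (cationic ring closure) or at C2–C3, this cut removes the ring and two stereocentres together and leaves two achiral building blocks.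
- The forward reaction needs the E-dienol 11 from 7, an endo transition state, the acyl group next to the hydroxylated terminus, and one alkene face of 10 selected by a chiral titanium TADDOLate.

**7 ⇒ 3 + 4; 3 ⇒ 2 ⇒ 1 (aryl–carbonyl bond).** The ketone is cut between the carbonyl carbon and the methyl-bearing ring. Friedel–Crafts acylation of 2 would be one step shorter, but Lewis acids strong enough to acylate also cleave benzyl ethers of guaiacols. Instead the aryllithium 5, from bromide 3, adds to nitrile 4. Bromide 3 comes from 2 by bromination para to methoxy, and 2 from creosol 1 by benzylation.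

**10 ⇒ 8 + 9 (the C=C bond).** Cross metathesis of acryloyl imide 8 with allyl benzyl ether 9 gives 10 in one step with E geometry. Olefination of an aldehyde, ester hydrolysis and N-acylation would need three.

## Roads not taken

**Alternative 1:** The cut is at C2–C3 and C1–C8a, which divides the skeleton into two identical brominated cinnamoyl imides A1.
- *Forward step:* one-electron oxidation couples the β-carbons of two molecules of A1. One resulting quinone methide is attacked by the other ring para to its methoxy group, and tautomerisation gives the dihydronaphthalene A2.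
- *Merits:* one monomer supplies every carbon, and ring B and two stereocentres arise in one operation. The aryl group enters C1 trans to the C2 acyl group as the ring closes, so C1 needs no later correction. In this respect the road is better than the chosen plan, which spends steps 7 and 8 on C1.
- *Weak points:* A2 carries a C3=C4 double bond and the same imide on both arms. Cis-hydrogenation anti to the C2 substituent would give the C2/C3 cis compound, so an epimerisation at C3 would have to follow. Once C3 is saturated the two arms differ only by position, and selective acetylation of the C2 arm has no handle. Two bromines must be put on and taken off, the radical coupling is divided among several coupling modes, and two equivalents of auxiliary are consumed.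
- *Comparison:* this road reaches the skeleton faster but reaches the monoacetate more slowly and less surely. The chosen plan pays for C1 with a tether, but its arms are different from step 5 onward and the trans C2/C3 relation is copied from an alkene.

**Alternative 2:** The cut is inside ring A, at C4a–C8a and C7–C8, leaving the open-chain furan–alkyne A3.
- *Forward step:* heating A3 brings the furan across the terminal alkyne in an intramolecular [4+2] that closes ring B through a four-atom tether. The oxygen bridge then opens and ring A aromatises to the C7 phenol of A4.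
- *Merits:* A4 is one hydrogenolysis from 19, with the acetate and all three stereocentres already in place. This is the shortest endgame of the four roads, against five steps after the key step in the chosen plan.
- *Weak points:* A3 must carry all three contiguous stereocentres in an open chain, including the C1 methine with aryl and alkynyl groups, where no ring helps to relate them. The difficulty is moved, not removed. An unactivated terminal alkyne on a four-atom tether needs forcing temperatures, which an acetate and an electron-rich alkoxyfuran must survive. The bridge must open towards C7 only. A benzene ring that can be bought is built instead.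
- *Comparison:* the chosen plan has the longer endgame. Against that, 7 and 10 are achiral and are reached in three steps and one step, whereas A3 needs a long stereocontrolled chain synthesis before its key step can be tried.

**Alternative 3:** The cut is at C1–C2, leaving the p-hydroxy diarylcarbinol A5 with a malonate on the C3 side chain.
- *Forward step:* mild base dehydrates A5 to the p-quinone methide. The malonate adds to C1 reversibly and closes ring B, and the equilibrium settles on A6, with aryl and vinyl cis.
- *Merits:* C1 is set by equilibrium, which is more forgiving than the kinetically directed hydride of step 8, and both carbinol epimers converge. Only C3 has to be made asymmetrically. The arms are different from the start (ester and vinyl).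
- *Weak points:* five to six operations follow A6: decarboxylation at high temperature with C2 set by protonation, ester reduction, acetylation, oxidative cleavage of the vinyl group with loss of one carbon in the presence of electron-rich arenes and a free phenol, reduction, and debenzylation. A5 itself requires an arene with two different ortho side chains, built linearly.
- *Comparison:* this road is safer at C1, and the chosen plan has only the tether to set against that. It is longer and linear, whereas the chosen plan forms both ring bonds and the C2/C3 pair in one convergent step from two simple partners.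

Key step: step 5

Assumption: compounds 4, 8 and 9 and (R,R)-TADDOL are taken as purchasable; tetralin numbering (C1 aryl-bearing, C2 acyl- or acetoxymethyl-bearing, C3 oxymethyl-bearing) is used for all ring B compounds.

## Route

Step 1
Reactants: 1 creosol (2-methoxy-4-methylphenol)
Product: 2 1-(benzyloxy)-2-methoxy-4-methylbenzene
Conditions: BnBr, K2CO3, DMF, rt
Reagents that add atoms: benzyl bromide, BrCc1ccccc1
Why: Williamson etherification of the phenoxide; the benzyl ether masks the future C7 phenol until the final hydrogenolysis.

Step 2
Reactants: 2 1-(benzyloxy)-2-methoxy-4-methylbenzene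
Product: 3 1-(benzyloxy)-5-bromo-2-methoxy-4-methylbenzene
Conditions: NBS, MeCN, 0 °C to rt, dark
Reagents that add atoms: N-bromosuccinimide, O=C1CCC(=O)N1Br
Why: Electrophilic aromatic bromination; the position para to methoxy and ortho to methyl is the most activated and accessible one, and a polar solvent without initiator suppresses benzylic bromination.

Step 3
Reactants: 3 1-(benzyloxy)-5-bromo-2-methoxy-4-methylbenzene; 4 4-(benzyloxy)-3-methoxybenzonitrile
Product: 7 [5-(benzyloxy)-4-methoxy-2-methylphenyl][4-(benzyloxy)-3-methoxyphenyl]methanone, via aryllithium 5 (not isolated), via lithium ketimide 6 (not isolated)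
Conditions: n-BuLi, THF, −78 °C; then 4, −78 to 0 °C; then 2 M HCl, THF, 40 °C
Reagents that add atoms: water, O
Why: Bromine–lithium exchange followed by addition of the aryllithium to the nitrile, which stops at the lithium ketimide so that no tertiary carbinol can form; acid hydrolysis of the imine gives the diaryl ketone with the methyl group ortho to the carbonyl.

Step 4
Reactants: 8 3-acryloyloxazolidin-2-one; 9 allyl benzyl ether
Product: 10 3-[(E)-4-(benzyloxy)but-2-enoyl]oxazolidin-2-one
Conditions: second-generation Hoveyda–Grubbs catalyst RuCl2(H2IMes)(=CH-C6H4-2-OiPr) (3 mol%), 9 (2 equiv), CH2Cl2, 40 °C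
Reagents that add atoms: none
Why: Olefin cross metathesis between an electron-poor acryloyl imide and an unhindered terminal alkene favours the cross product and the E isomer, with ethylene leaving the mixture.

Step 5
Reactants: 7 [5-(benzyloxy)-4-methoxy-2-methylphenyl][4-(benzyloxy)-3-methoxyphenyl]methanone; 10 3-[(E)-4-(benzyloxy)but-2-enoyl]oxazolidin-2-one
Product: 12 3-{[(1R,2S,3R)-7-(benzyloxy)-1-[4-(benzyloxy)-3-methoxyphenyl]-3-[(benzyloxy)methyl]-1-hydroxy-6-methoxy-1,2,3,4-tetrahydronaphthalen-2-yl]carbonyl}oxazolidin-2-one, via E-dienol 11 (not isolated)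
Conditions: TiCl2(OiPr)2 (1.1 equiv), (R,R)-TADDOL (1.2 equiv), 4 Å MS, toluene, rt; then 10 (1.0 equiv), 7 (1.2 equiv), degassed, hν (365 nm), −20 °C; cold aq NaHCO3
Reagents that add atoms: none
Why: Excitation of 7, intersystem crossing and 1,5-hydrogen transfer from the ortho methyl group give the dienols, of which the Z isomer returns rapidly to 7 while the E isomer 11 (OH outside, aryl inside) persists long enough to be trapped. 11 then adds as an electron-rich diene to 10, held s-cis by two-point binding on the tetravalent titanium complex TiCl2[(R,R)-TADDOLate], in a concerted, asynchronous, suprafacial [4+2] cycloaddition; the closest known reaction type is the photoenolisation/Diels–Alder trapping of 2-alkylaryl ketones combined with titanium TADDOLate activation of N-enoyl oxazolidinones. Ring B is closed by this intermolecular [4+2] annulation, in which the diene carbons C4, C4a, C8a and C1 join the two alkene carbons through the new C1–C2 and C3–C4 bonds while ring A regains aromaticity. The hydroxyl donor at C1 makes C4 the nucleophilic terminus, which bonds to the β-carbon of the enoyl imide, so the acyl carbon lands on C2. C2 and C3 are set absolutely by the ligand, which should leave the Cα-Re face of the chelated imide open (C2 S, C3 R), and relatively by the E geometry of 10, which becomes the trans relation. C1 (R) follows from the endo position of the chelated acyl group under the diene together with the outside hydroxyl, which places OH cis to the acyl group; this centre is provisional and is rewritten in step 8. The step needs facial selectivity without an unselective background reaction: free 10 is a poor trap for 11, which then simply reverts to 7, so product should arise mainly from titanium-bound 10.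

Step 6
Reactants: 12 3-{[(1R,2S,3R)-7-(benzyloxy)-1-[4-(benzyloxy)-3-methoxyphenyl]-3-[(benzyloxy)methyl]-1-hydroxy-6-methoxy-1,2,3,4-tetrahydronaphthalen-2-yl]carbonyl}oxazolidin-2-one
Product: 13 (1R,2R,3R)-7-(benzyloxy)-1-[4-(benzyloxy)-3-methoxyphenyl]-3-[(benzyloxy)methyl]-2-(hydroxymethyl)-6-methoxy-1,2,3,4-tetrahydronaphthalen-1-ol
Conditions: LiBH4, MeOH (1 equiv), THF, 0 °C
Reagents that add atoms: none
Why: Reductive cleavage of an N-acyl oxazolidinone by lithium borohydride at the chelation-activated exocyclic carbonyl gives the primary alcohol and releases the oxazolidinone; no stereocentre is touched, and the change of the C2 descriptor from S to R reflects only the new substituent priorities.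

Step 7
Reactants: 13 (1R,2R,3R)-7-(benzyloxy)-1-[4-(benzyloxy)-3-methoxyphenyl]-3-[(benzyloxy)methyl]-2-(hydroxymethyl)-6-methoxy-1,2,3,4-tetrahydronaphthalen-1-ol
Product: 14 (1R,2R,3R)-7-(benzyloxy)-1-[4-(benzyloxy)-3-methoxyphenyl]-3-[(benzyloxy)methyl]-2-{[(diisopropylsilyl)oxy]methyl}-6-methoxy-1,2,3,4-tetrahydronaphthalen-1-ol
Conditions: iPr2SiHCl, imidazole, CH2Cl2, 0 °C
Reagents that add atoms: chlorodiisopropylsilane, CC(C)[SiH](Cl)C(C)C
Why: Silylation of an alcohol with a chlorosilane; the primary hydroxyl reacts while the hindered tertiary diaryl carbinol does not, which places the Si–H bond on the C2 arm.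

Step 8
Reactants: 14 (1R,2R,3R)-7-(benzyloxy)-1-[4-(benzyloxy)-3-methoxyphenyl]-3-[(benzyloxy)methyl]-2-{[(diisopropylsilyl)oxy]methyl}-6-methoxy-1,2,3,4-tetrahydronaphthalen-1-ol
Product: 17 [(1S,2R,3R)-7-(benzyloxy)-1-[4-(benzyloxy)-3-methoxyphenyl]-3-[(benzyloxy)methyl]-6-methoxy-1,2,3,4-tetrahydronaphthalen-2-yl]methanol, via carbenium ion 15 (not isolated), via silyl trifluoroacetate 16 (not isolated)
Conditions: TFA (3 equiv), CH2Cl2 (0.01 M), −40 to 0 °C; then TBAF, THF, rt
Reagents that add atoms: none
Why: Tethered ionic hydrogenation: acid ionises the doubly benzylic tertiary carbinol to the diarylcarbenium ion 15, whose Si–H bond can reach C1 only through a six-membered transition state on the face of the C2 arm, so hydrogen enters cis to that arm and the aryl group ends trans to it (C1 S), the opposite of what an external silane would give. The closest known reaction type is intramolecular hydride transfer from alkoxy(dialkyl)silanes to benzylic carbocations of tetralins; high dilution excludes intermolecular transfer and fluoride then frees the C2 carbinol from silicon.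

Step 9
Reactants: 17 [(1S,2R,3R)-7-(benzyloxy)-1-[4-(benzyloxy)-3-methoxyphenyl]-3-[(benzyloxy)methyl]-6-methoxy-1,2,3,4-tetrahydronaphthalen-2-yl]methanol
Product: 18 [(1S,2R,3R)-7-(benzyloxy)-1-[4-(benzyloxy)-3-methoxyphenyl]-3-[(benzyloxy)methyl]-6-methoxy-1,2,3,4-tetrahydronaphthalen-2-yl]methyl acetate
Conditions: Ac2O, pyridine, DMAP (cat.), CH2Cl2, 0 °C to rt
Reagents that add atoms: acetic anhydride, CC(=O)OC(C)=O
Why: Acylation of the only free hydroxyl by nucleophilic catalysis; every other oxygen is a benzyl or methyl ether, so the acetate can go only to the C2 arm.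

Step 10
Reactants: 18 [(1S,2R,3R)-7-(benzyloxy)-1-[4-(benzyloxy)-3-methoxyphenyl]-3-[(benzyloxy)methyl]-6-methoxy-1,2,3,4-tetrahydronaphthalen-2-yl]methyl acetate
Product: 19 [(1S,2R,3R)-7-hydroxy-1-(4-hydroxy-3-methoxyphenyl)-3-(hydroxymethyl)-6-methoxy-1,2,3,4-tetrahydronaphthalen-2-yl]methyl acetate
Conditions: H2 (1 atm), 10% Pd/C, EtOAc, rt
Reagents that add atoms: none
Why: Hydrogenolysis of two aryl benzyl ethers and one alkyl benzyl ether on palladium under neutral conditions; the acetate, the C1–H bond and the three stereocentres are inert, and the absence of base or acid keeps the acetyl group on the C2 arm.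

## Compound list

1 | creosol (2-methoxy-4-methylphenol) | Cc1ccc(O)c(OC)c1 | starting material
2 | 1-(benzyloxy)-2-methoxy-4-methylbenzene | Cc1ccc(OCc2ccccc2)c(OC)c1 | intermediate
3 | 1-(benzyloxy)-5-bromo-2-methoxy-4-methylbenzene | Cc1cc(OC)c(OCc2ccccc2)cc1Br | intermediate
4 | 4-(benzyloxy)-3-methoxybenzonitrile | COc1cc(C#N)ccc1OCc1ccccc1 | starting material
5 | [5-(benzyloxy)-4-methoxy-2-methylphenyl]lithium | Cc1cc(OC)c(OCc2ccccc2)cc1[Li] | intermediate
6 | lithium ketimide of 7, N-lithio-1-[5-(benzyloxy)-4-methoxy-2-methylphenyl]-1-[4-(benzyloxy)-3-methoxyphenyl]methanimine | Cc1cc(OC)c(OCc2ccccc2)cc1C(=N[Li])c1ccc(OCc2ccccc2)c(OC)c1 | intermediate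
7 | [5-(benzyloxy)-4-methoxy-2-methylphenyl][4-(benzyloxy)-3-methoxyphenyl]methanone | Cc1cc(OC)c(OCc2ccccc2)cc1C(=O)c1ccc(OCc2ccccc2)c(OC)c1 | intermediate
8 | 3-acryloyloxazolidin-2-one | C=CC(=O)N1CCOC1=O | starting material
9 | allyl benzyl ether | C=CCOCc1ccccc1 | starting material
10 | 3-[(E)-4-(benzyloxy)but-2-enoyl]oxazolidin-2-one | O=C(/C=C/COCc1ccccc1)N1CCOC1=O | intermediate
11 | (E)-[4-(benzyloxy)-3-methoxyphenyl][3-(benzyloxy)-4-methoxy-6-methylidenecyclohexa-2,4-dien-1-ylidene]methanol (E-dienol) | C=C1C=C(OC)C(OCc2ccccc2)=C/C1=C(\O)c1ccc(OCc2ccccc2)c(OC)c1 | intermediate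
12 | 3-{[(1R,2S,3R)-7-(benzyloxy)-1-[4-(benzyloxy)-3-methoxyphenyl]-3-[(benzyloxy)methyl]-1-hydroxy-6-methoxy-1,2,3,4-tetrahydronaphthalen-2-yl]carbonyl}oxazolidin-2-one | COc1cc([C@@]2(O)c3cc(OCc4ccccc4)c(OC)cc3C[C@@H](COCc3ccccc3)[C@@H]2C(=O)N2CCOC2=O)ccc1OCc1ccccc1 | intermediate
13 | (1R,2R,3R)-7-(benzyloxy)-1-[4-(benzyloxy)-3-methoxyphenyl]-3-[(benzyloxy)methyl]-2-(hydroxymethyl)-6-methoxy-1,2,3,4-tetrahydronaphthalen-1-ol | COc1cc([C@@]2(O)c3cc(OCc4ccccc4)c(OC)cc3C[C@@H](COCc3ccccc3)[C@@H]2CO)ccc1OCc1ccccc1 | intermediate
14 | (1R,2R,3R)-7-(benzyloxy)-1-[4-(benzyloxy)-3-methoxyphenyl]-3-[(benzyloxy)methyl]-2-{[(diisopropylsilyl)oxy]methyl}-6-methoxy-1,2,3,4-tetrahydronaphthalen-1-ol | COc1cc([C@@]2(O)c3cc(OCc4ccccc4)c(OC)cc3C[C@@H](COCc3ccccc3)[C@@H]2CO[SiH](C(C)C)C(C)C)ccc1OCc1ccccc1 | intermediate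
15 | C1 carbenium ion formed from 14 by loss of the C1 hydroxyl | COc1cc([C+]2c3cc(OCc4ccccc4)c(OC)cc3C[C@@H](COCc3ccccc3)[C@@H]2CO[SiH](C(C)C)C(C)C)ccc1OCc1ccccc1 | intermediate
16 | {[(1S,2R,3R)-7-(benzyloxy)-1-[4-(benzyloxy)-3-methoxyphenyl]-3-[(benzyloxy)methyl]-6-methoxy-1,2,3,4-tetrahydronaphthalen-2-yl]methoxy}diisopropylsilyl trifluoroacetate | COc1cc([C@H]2c3cc(OCc4ccccc4)c(OC)cc3C[C@@H](COCc3ccccc3)[C@@H]2CO[Si](OC(=O)C(F)(F)F)(C(C)C)C(C)C)ccc1OCc1ccccc1 | intermediate
17 | [(1S,2R,3R)-7-(benzyloxy)-1-[4-(benzyloxy)-3-methoxyphenyl]-3-[(benzyloxy)methyl]-6-methoxy-1,2,3,4-tetrahydronaphthalen-2-yl]methanol | COc1cc([C@H]2c3cc(OCc4ccccc4)c(OC)cc3C[C@@H](COCc3ccccc3)[C@@H]2CO)ccc1OCc1ccccc1 | intermediate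
18 | [(1S,2R,3R)-7-(benzyloxy)-1-[4-(benzyloxy)-3-methoxyphenyl]-3-[(benzyloxy)methyl]-6-methoxy-1,2,3,4-tetrahydronaphthalen-2-yl]methyl acetate | COc1cc([C@H]2c3cc(OCc4ccccc4)c(OC)cc3C[C@@H](COCc3ccccc3)[C@@H]2COC(C)=O)ccc1OCc1ccccc1 | intermediate
19 | [(1S,2R,3R)-7-hydroxy-1-(4-hydroxy-3-methoxyphenyl)-3-(hydroxymethyl)-6-methoxy-1,2,3,4-tetrahydronaphthalen-2-yl]methyl acetate | COc1cc([C@H]2c3cc(O)c(OC)cc3C[C@@H](CO)[C@@H]2COC(C)=O)ccc1O | target

## Step count and least certain steps

Total: 10 steps. Longest linear sequence: 9 steps (steps 1, 2, 3, 5, 6, 7, 8, 9, 10 from creosol 1); step 4 is a one-step side branch.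

**Step 5 (key step).** The most likely failure is insufficient facial selectivity, or the wrong sense of it.
- The dienol is generated free in solution and may add to imide that is not on titanium.
- It may also exchange onto titanium through its own hydroxyl and react through a geometry other than the simple chelate model.
- The alkoxy-rich benzophenone may photoenolise sluggishly.
- The chlorotitanium Lewis acid may ionise and dehydrate the tertiary carbinol of the product, hence the low temperature and cold basic quench.

The fallback replaces catalyst control by a covalent auxiliary and sets out from 9 and 7. (R)-4-Benzyloxazolidin-2-one is N-acylated with acryloyl chloride to (R)-3-acryloyl-4-benzyloxazolidin-2-one F1. Cross metathesis of F1 with 9 under the conditions of step 4 gives (R)-4-benzyl-3-[(E)-4-(benzyloxy)but-2-enoyl]oxazolidin-2-one F2. Irradiation of 7 with F2 chelated on achiral TiCl2(OiPr)2 should give the auxiliary-bearing adduct (R)-4-benzyl-3-{[(1R,2S,3R)-7-(benzyloxy)-1-[4-(benzyloxy)-3-methoxyphenyl]-3-[(benzyloxy)methyl]-1-hydroxy-6-methoxy-1,2,3,4-tetrahydronaphthalen-2-yl]carbonyl}oxazolidin-2-one F3, because the benzyl group of the auxiliary shields the Cα-Si face. LiBH4 cleavage as in step 6 then returns the sequence to 13.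

**Step 8.** What may go wrong is loss of the tether before hydride transfer (acid cleavage of the Si–O bond). Other risks are intermolecular hydride transfer at too high a concentration, which would deliver hydrogen anti to the C2 arm, and loss of the C2 proton from the cation, which would scramble C2.

The fallback sets out from 13 and uses heterogeneous hydrogenolysis in place of ionic reduction. Selective acetylation of the primary hydroxyl (Ac2O, pyridine, 0 °C) gives [(1R,2R,3R)-7-(benzyloxy)-1-[4-(benzyloxy)-3-methoxyphenyl]-3-[(benzyloxy)methyl]-1-hydroxy-6-methoxy-1,2,3,4-tetrahydronaphthalen-2-yl]methyl acetate F4. Hydrogenolysis of its tertiary benzylic C–O bond over Raney Ni in EtOAc, which on nickel proceeds with retention, should put hydrogen where the hydroxyl stood, cis to the C2 arm. This rejoins the route at 18; benzyl ethers lost at this point only anticipate step 10.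

**Step 6.** The risk is retro-aldol opening of ring B. Under the basic hydride conditions the tertiary alkoxide of this β-hydroxy imide can expel the imide enolate, and the liberated diaryl ketone would then be reduced irreversibly.

The fallback sets out from 12 and removes the free hydroxyl from play. N-(Trimethylsilyl)imidazole in CH2Cl2 gives 3-{[(1R,2S,3R)-7-(benzyloxy)-1-[4-(benzyloxy)-3-methoxyphenyl]-3-[(benzyloxy)methyl]-6-methoxy-1-[(trimethylsilyl)oxy]-1,2,3,4-tetrahydronaphthalen-2-yl]carbonyl}oxazolidin-2-one F5. LiBH4 then cleaves the imide to [(1R,2R,3R)-7-(benzyloxy)-1-[4-(benzyloxy)-3-methoxyphenyl]-3-[(benzyloxy)methyl]-6-methoxy-1-[(trimethylsilyl)oxy]-1,2,3,4-tetrahydronaphthalen-2-yl]methanol F6. K2CO3 in MeOH removes the trimethylsilyl group and the route is rejoined at 13.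

**Step 4.** The metathesis may stall through chelation of the imide carbonyl to the ruthenium carbene, or the allyl ether may isomerise to the enol ether and erode the cross product.

The fallback sets out from 9 and builds the double bond by carbonyl olefination. Ozonolysis (O3, CH2Cl2, −78 °C; Me2S) gives benzyloxyacetaldehyde F7. A Horner–Wadsworth–Emmons reaction of F7 with the known reagent diethyl [2-oxo-2-(2-oxooxazolidin-3-yl)ethyl]phosphonate (LiCl, iPr2NEt, MeCN) returns to 10 with E geometry.

## Further compounds

F1 | step 5 | (R)-3-acryloyl-4-benzyloxazolidin-2-one | C=CC(=O)N1[C@H](Cc2ccccc2)COC1=O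
F2 | step 5 | (R)-4-benzyl-3-[(E)-4-(benzyloxy)but-2-enoyl]oxazolidin-2-one | O=C(/C=C/COCc1ccccc1)N1[C@H](Cc2ccccc2)COC1=O
F3 | step 5 | (R)-4-benzyl-3-{[(1R,2S,3R)-7-(benzyloxy)-1-[4-(benzyloxy)-3-methoxyphenyl]-3-[(benzyloxy)methyl]-1-hydroxy-6-methoxy-1,2,3,4-tetrahydronaphthalen-2-yl]carbonyl}oxazolidin-2-one | COc1cc([C@@]2(O)c3cc(OCc4ccccc4)c(OC)cc3C[C@@H](COCc3ccccc3)[C@@H]2C(=O)N2[C@H](Cc3ccccc3)COC2=O)ccc1OCc1ccccc1
F4 | step 8 | [(1R,2R,3R)-7-(benzyloxy)-1-[4-(benzyloxy)-3-methoxyphenyl]-3-[(benzyloxy)methyl]-1-hydroxy-6-methoxy-1,2,3,4-tetrahydronaphthalen-2-yl]methyl acetate | COc1cc([C@@]2(O)c3cc(OCc4ccccc4)c(OC)cc3C[C@@H](COCc3ccccc3)[C@@H]2COC(C)=O)ccc1OCc1ccccc1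
F5 | step 6 | 3-{[(1R,2S,3R)-7-(benzyloxy)-1-[4-(benzyloxy)-3-methoxyphenyl]-3-[(benzyloxy)methyl]-6-methoxy-1-[(trimethylsilyl)oxy]-1,2,3,4-tetrahydronaphthalen-2-yl]carbonyl}oxazolidin-2-one | COc1cc([C@@]2(O[Si](C)(C)C)c3cc(OCc4ccccc4)c(OC)cc3C[C@@H](COCc3ccccc3)[C@@H]2C(=O)N2CCOC2=O)ccc1OCc1ccccc1
F6 | step 6 | [(1R,2R,3R)-7-(benzyloxy)-1-[4-(benzyloxy)-3-methoxyphenyl]-3-[(benzyloxy)methyl]-6-methoxy-1-[(trimethylsilyl)oxy]-1,2,3,4-tetrahydronaphthalen-2-yl]methanol | COc1cc([C@@]2(O[Si](C)(C)C)c3cc(OCc4ccccc4)c(OC)cc3C[C@@H](COCc3ccccc3)[C@@H]2CO)ccc1OCc1ccccc1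
F7 | step 4 | benzyloxyacetaldehyde | O=CCOCc1ccccc1
A1 | alternative 1 | 4-benzyl-3-[(E)-3-(3-bromo-4-hydroxy-5-methoxyphenyl)prop-2-enoyl]oxazolidin-2-one (auxiliary enantiomer chosen for the C1 and C2 configuration of A2; the structures of A1 and A2 do not show its hand) | COc1cc(/C=C/C(=O)N2C(Cc3ccccc3)COC2=O)cc(Br)c1O
A2 | alternative 1 | trans-8-bromo-1-(3-bromo-4-hydroxy-5-methoxyphenyl)-7-hydroxy-6-methoxy-1,2-dihydronaphthalene-2,3-dicarbonyl bis(4-benzyloxazolidin-2-one) imide | COc1cc([C@H]2c3c(Br)c(O)c(OC)cc3C=C(C(=O)N3C(Cc4ccccc4)COC3=O)[C@@H]2C(=O)N2C(Cc3ccccc3)COC2=O)cc(Br)c1O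
A3 | alternative 2 | 2-{1-[4-(benzyloxy)-3-methoxyphenyl]prop-2-yn-1-yl}-3-[(benzyloxy)methyl]-4-(4-methoxyfuran-2-yl)butyl acetate, the three stereocentres configured as in 19 | COc1coc(C[C@@H](COCc2ccccc2)[C@H](COC(C)=O)[C@H](C#C)c2ccc(OCc3ccccc3)c(OC)c2)c1
A4 | alternative 2 | [(1S,2R,3R)-1-[4-(benzyloxy)-3-methoxyphenyl]-3-[(benzyloxy)methyl]-7-hydroxy-6-methoxy-1,2,3,4-tetrahydronaphthalen-2-yl]methyl acetate | COc1cc([C@H]2c3cc(O)c(OC)cc3C[C@@H](COCc3ccccc3)[C@@H]2COC(C)=O)ccc1OCc1ccccc1
A5 | alternative 3 | dimethyl 2-[1-{4-(benzyloxy)-2-[hydroxy(4-hydroxy-3-methoxyphenyl)methyl]-5-methoxyphenyl}but-3-en-2-yl]malonate, C3 configured as in 19, carbinol centre as a mixture | COc1cc(C(O)c2cc(OCc3ccccc3)c(OC)cc2C[C@@H](C=C)C(C(=O)OC)C(=O)OC)ccc1O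
A6 | alternative 3 | dimethyl 7-(benzyloxy)-1-(4-hydroxy-3-methoxyphenyl)-6-methoxy-3-vinyl-3,4-dihydronaphthalene-2,2(1H)-dicarboxylate, aryl and vinyl cis | COc1cc([C@H]2c3cc(OCc4ccccc4)c(OC)cc3C[C@@H](C=C)C2(C(=O)OC)C(=O)OC)ccc1O
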